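**Retrosynthetic overview**
- Target ⇒ free (E)-2',4',6'-trihydroxy-3'-(1,1-dimethylallyl)chalcone by disconnecting O1–C2. In the forward direction an enantioselective 6-endo oxa-Michael addition of the 6'-OH closes ring C last and sets C2 as S.
- Chalcone ⇒ reverse-prenylated phloroacetophenone + O-silyl vanillin (Claisen–Schmidt condensation; ring B is bought as vanillin).
- Reverse-prenyl ketone ⇒ 4-O-prenyl phloroacetophenone (aromatic Claisen) ⇒ phloroacetophenone + prenyl bromide (C–O bond; ring A is bought).
- Ring order: rings A and B enter as arenes; ring C is the only ring formed, in the final step.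

Assumption: the stereocentre in the SMILES reads as (2S), and commercial 2,4,6-trihydroxyacetophenone monohydrate is dried before use and counted as compound 1.

**Route**

Step 1
Reactants: 1 1-(2,4,6-trihydroxyphenyl)ethanone (phloroacetophenone); 2 1-bromo-3-methylbut-2-ene (prenyl bromide)
Product: 3 1-[2,6-dihydroxy-4-(3-methylbut-2-en-1-yloxy)phenyl]ethanone
Conditions: 2 (1.05 equiv), K2CO3 (1.1 equiv), acetone, reflux, 5 h
Reagents that add atoms: prenyl bromide (compound 2), CC(C)=CCBr
Why: Williamson ether synthesis; the 4-OH is the most acidic hydroxyl and the only one not hydrogen-bonded to the acetyl group, so one equivalent of base and bromide in acetone alkylates it preferentially on oxygen (di-O- and C-prenylated by-products are removed by chromatography).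

Step 2
Reactants: 3 1-[2,6-dihydroxy-4-(3-methylbut-2-en-1-yloxy)phenyl]ethanone
Product: 5 1-[2,4,6-trihydroxy-3-(2-methylbut-3-en-2-yl)phenyl]ethanone, via ortho-dienone 4 (not isolated)
Conditions: PhNEt2, 190 °C, sealed tube under argon, 1.5 h; cold 1 M HCl wash
Reagents that add atoms: none
Why: Aromatic Claisen rearrangement ([3,3]-sigmatropic shift) transfers the prenyl unit with allylic inversion to one of the two equivalent ortho carbons, and tautomerisation of dienone 4 restores the arene; the para position carries the acetyl group, so no Cope relay to a normal prenyl group can occur.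

Step 3
Reactants: 6 4-hydroxy-3-methoxybenzaldehyde (vanillin); 7 tert-butylchlorodimethylsilane
Product: 8 4-[(tert-butyldimethylsilyl)oxy]-3-methoxybenzaldehyde
Conditions: 7 (1.1 equiv), imidazole (1.5 equiv), DMF, rt, 3 h
Reagents that add atoms: tert-butylchlorodimethylsilane (compound 7), CC(C)(C)[Si](C)(C)Cl
Why: Standard imidazole-promoted silyl ether formation; it masks the para phenol so that the aldehyde is not deactivated as a phenoxide in step 4.

Step 4
Reactants: 5 1-[2,4,6-trihydroxy-3-(2-methylbut-3-en-2-yl)phenyl]ethanone; 8 4-[(tert-butyldimethylsilyl)oxy]-3-methoxybenzaldehyde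
Product: 11 (E)-3-(4-hydroxy-3-methoxyphenyl)-1-[2,4,6-trihydroxy-3-(2-methylbut-3-en-2-yl)phenyl]prop-2-en-1-one, via aldol adduct 9 (not isolated), via silyl chalcone 10 (not isolated)
Conditions: LiN(SiMe3)2 (5.2 equiv), THF, −78 °C, 1 h; 8 (1.1 equiv), −78 °C → rt, 16 h; AcOH (8 equiv), 0 °C; then Bu4NF (1.5 equiv), 0 °C, 30 min; chromatography with 0.5% AcOH in the eluent
Reagents that add atoms: none
Why: Claisen–Schmidt aldol condensation through the polylithiated ketone (three phenoxides plus enolate) with E1cB loss of hydroxide from aldolate 9 to give the (E)-enone, which stays ring-open in strong base; fast acidification and acetic-acid-buffered fluoride desilylation keep the cyclisation-prone chalcone out of the weakly basic range.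

Step 5
Reactants: 11 (E)-3-(4-hydroxy-3-methoxyphenyl)-1-[2,4,6-trihydroxy-3-(2-methylbut-3-en-2-yl)phenyl]prop-2-en-1-one
Product: 12 (2S)-5,7-dihydroxy-2-(4-hydroxy-3-methoxyphenyl)-6-(2-methylbut-3-en-2-yl)-2,3-dihydro-4H-chromen-4-one
Conditions: 3-{[3,5-bis(trifluoromethyl)phenyl]amino}-4-[(6'-methoxycinchonan-9-yl)amino]cyclobut-3-ene-1,2-dione (9-epi-quinine- or 9-epi-quinidine-derived squaramide, 10 mol%; pseudo-enantiomer chosen for (2S)-12), MTBE/toluene 1:1, 0.05 M, −20 °C, 48 h; AcOH (0.2 equiv) quench at −20 °C
Reagents that add atoms: none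
Why: Proposed new method: a bifunctional tertiary-amine/squaramide catalyst is asked to perform an intramolecular oxa-Michael addition on an unprotected, non-activated 2',6'-dihydroxychalcone, as chalcone isomerase does; the squaramide N–H pair binds the enone carbonyl (held s-cis by the hydrogen bond from the buttressed 2'-OH), the quinuclidine deprotonates the only accessible ortho phenol (6'-OH, the 2'-OH being shielded by the adjacent quaternary carbon), the phenoxide adds 6-endo to one face of Cβ inside the chiral ion pair to form O1–C2 and set C2 as S, and the quinuclidinium protonates the enolate; the closest known reaction types are the bifunctional thiourea-catalysed oxa-Michael cyclisation of phenols onto alkylidene β-ketoesters and the cinchona-alkaloid-catalysed, moderately selective cyclisation of simple 2'-hydroxychalcones, neither of which has been shown with regiocontrol between two free ortho phenols on a polyphenolic chalcone.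

**Compound list**

1 | 1-(2,4,6-trihydroxyphenyl)ethanone (phloroacetophenone) | CC(=O)c1c(O)cc(O)cc1O | starting material
2 | 1-bromo-3-methylbut-2-ene (prenyl bromide) | CC(C)=CCBr | starting material
3 | 1-[2,6-dihydroxy-4-(3-methylbut-2-en-1-yloxy)phenyl]ethanone | CC(=O)c1c(O)cc(OCC=C(C)C)cc1O | intermediate
4 | racemic 4-acetyl-3,5-dihydroxy-6-(2-methylbut-3-en-2-yl)cyclohexa-2,4-dien-1-one (ortho-dienone, not isolated) | CC(=O)C1=C(O)C(C(C)(C)C=C)C(=O)C=C1O | intermediate
5 | 1-[2,4,6-trihydroxy-3-(2-methylbut-3-en-2-yl)phenyl]ethanone | CC(=O)c1c(O)cc(O)c(C(C)(C)C=C)c1O | intermediate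
6 | 4-hydroxy-3-methoxybenzaldehyde (vanillin) | COc1cc(C=O)ccc1O | starting material
7 | tert-butylchlorodimethylsilane | CC(C)(C)[Si](C)(C)Cl | starting material
8 | 4-[(tert-butyldimethylsilyl)oxy]-3-methoxybenzaldehyde | COc1cc(C=O)ccc1O[Si](C)(C)C(C)(C)C | intermediate
9 | racemic 3-{4-[(tert-butyldimethylsilyl)oxy]-3-methoxyphenyl}-3-hydroxy-1-[2,4,6-trihydroxy-3-(2-methylbut-3-en-2-yl)phenyl]propan-1-one (aldol adduct, lithium salt in the flask, not isolated) | C=CC(C)(C)c1c(O)cc(O)c(C(=O)CC(O)c2ccc(O[Si](C)(C)C(C)(C)C)c(OC)c2)c1O | intermediate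
10 | (E)-3-{4-[(tert-butyldimethylsilyl)oxy]-3-methoxyphenyl}-1-[2,4,6-trihydroxy-3-(2-methylbut-3-en-2-yl)phenyl]prop-2-en-1-one (silyl chalcone, not isolated) | C=CC(C)(C)c1c(O)cc(O)c(C(=O)/C=C/c2ccc(O[Si](C)(C)C(C)(C)C)c(OC)c2)c1O | intermediate
11 | (E)-3-(4-hydroxy-3-methoxyphenyl)-1-[2,4,6-trihydroxy-3-(2-methylbut-3-en-2-yl)phenyl]prop-2-en-1-one | C=CC(C)(C)c1c(O)cc(O)c(C(=O)/C=C/c2ccc(O)c(OC)c2)c1O | intermediate
12 | (2S)-5,7-dihydroxy-2-(4-hydroxy-3-methoxyphenyl)-6-(2-methylbut-3-en-2-yl)-2,3-dihydro-4H-chromen-4-one | C=CC(C)(C)c1c(O)cc2c(c1O)C(=O)C[C@@H](c1ccc(O)c(OC)c1)O2 | target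

**Step count and risks**

Total steps: 5. Longest linear sequence: 4 (steps 1, 2, 4, 5); step 3 is a one-step side branch.

Three steps most likely to fail:

1. Step 5 (the proposed new oxa-Michael cyclisation). The risks are low enantiomeric excess, leakage to the 8-substituted regioisomer through the 2'-OH, and erosion of ee by retro-Michael ring opening. The sense of induction is not predictable and is read from the first run by circular dichroism: (2S)-flavanones show a negative Cotton effect near 290 nm and a positive one near 330 nm. That run settles the choice of pseudo-enantiomer. The fallback sets out from 11 and uses known chemistry only. NaOAc in refluxing EtOH cyclises 11 under thermodynamic control to the racemic flavanone F1, from which any 8-substituted isomer is removed by chromatography. Preparative chiral chromatography on an amylose tris(3,5-dimethylphenylcarbamate) phase then separates 12 from the (2R)-enantiomer F2, which is re-racemised with NaOAc and recycled. The fallback comes back to the route at 12.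

2. Step 4 (polyanion Claisen–Schmidt condensation). The risks are poor solubility or low reactivity of the polylithiated ketone, and partial racemic ring closure during the quench. The fallback sets out from 5 and 6 and is the classical protected route. MOMCl with iPr2NEt in CH2Cl2 converts 5 into 1-[2-hydroxy-4,6-bis(methoxymethoxy)-3-(2-methylbut-3-en-2-yl)phenyl]ethanone F3; which two hydroxyls are capped does not matter, because all are released together later. Vanillin 6 is converted in the same way into 3-methoxy-4-(methoxymethoxy)benzaldehyde F4. KOH in EtOH/H2O at rt condenses F3 and F4 to the tris-MOM chalcone F5. HCl in MeOH at rt then removes the three MOM groups, leaving the terminal alkene untouched, and the fallback comes back to the route at 11.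

3. Step 2 (thermal Claisen rearrangement). The risks are the abnormal Claisen rearrangement and closure of the new phenol onto the tertiary allyl group (dihydrobenzofuran formation), plus some loss of the prenyl group. The fallback sets out from 3 and changes to a trap-and-release sequence. N,O-bis(trimethylsilyl)acetamide converts 3 into 1-[4-(3-methylbut-2-en-1-yloxy)-2,6-bis(trimethylsilyloxy)phenyl]ethanone F6. This is heated in PhNEt2 at 190 °C with excess silylating agent, so the phenol released by the rearrangement is captured at once as 1-[3-(2-methylbut-3-en-2-yl)-2,4,6-tris(trimethylsilyloxy)phenyl]ethanone F7. With no free OH next to the allyl group, neither side reaction can start. Methanolysis (MeOH, citric acid, rt) then brings the fallback back to the route at 5.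

**Further compounds**

F1 | step 5 | racemic 5,7-dihydroxy-2-(4-hydroxy-3-methoxyphenyl)-6-(2-methylbut-3-en-2-yl)-2,3-dihydro-4H-chromen-4-one | C=CC(C)(C)c1c(O)cc2c(c1O)C(=O)CC(c1ccc(O)c(OC)c1)O2
F2 | step 5 | (2R)-5,7-dihydroxy-2-(4-hydroxy-3-methoxyphenyl)-6-(2-methylbut-3-en-2-yl)-2,3-dihydro-4H-chromen-4-one | C=CC(C)(C)c1c(O)cc2c(c1O)C(=O)C[C@H](c1ccc(O)c(OC)c1)O2
F3 | step 4 | 1-[2-hydroxy-4,6-bis(methoxymethoxy)-3-(2-methylbut-3-en-2-yl)phenyl]ethanone | CC(=O)c1c(OCOC)cc(OCOC)c(C(C)(C)C=C)c1O
F4 | step 4 | 3-methoxy-4-(methoxymethoxy)benzaldehyde | COCOc1ccc(C=O)cc1OC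
F5 | step 4 | (E)-1-[2-hydroxy-4,6-bis(methoxymethoxy)-3-(2-methylbut-3-en-2-yl)phenyl]-3-[3-methoxy-4-(methoxymethoxy)phenyl]prop-2-en-1-one | C=CC(C)(C)c1c(OCOC)cc(OCOC)c(C(=O)/C=C/c2ccc(OCOC)c(OC)c2)c1O
F6 | step 2 | 1-[4-(3-methylbut-2-en-1-yloxy)-2,6-bis(trimethylsilyloxy)phenyl]ethanone | CC(=O)c1c(O[Si](C)(C)C)cc(OCC=C(C)C)cc1O[Si](C)(C)C
F7 | step 2 | 1-[3-(2-methylbut-3-en-2-yl)-2,4,6-tris(trimethylsilyloxy)phenyl]ethanone | CC(=O)c1c(O[Si](C)(C)C)cc(O[Si](C)(C)C)c(C(C)(C)C=C)c1O[Si](C)(C)C
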